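**Strategy.** The route rests on disconnecting ring A at the C3–C4 bond (drimane numbering). Ring B, with its C8 methyl, C7=C8 alkene and C5 stereocentre, is (S)-carvone, and the isopropenyl carbon of carvone becomes the gem-dimethyl carbon C4 flanking the C3 carbonyl. In one operation an iron hydride delivers a hydrogen atom to the isopropenyl group and the resulting tertiary C4 radical closes ring A onto a pendant nitrile, giving the C3 ketone and the trans-decalin. The precursor is carvone carrying methyl and 2-cyanoethyl groups at C10, the cyanoethyl arm anti to the isopropenyl arm. The C9 side chain with the isofraxidin ether is then delivered by a glycolate Ireland–Claisen rearrangement.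

Key step: step 3

**Remarks.**
- Drimane numbering is used for all bicyclic compounds: ring A = C1–C5 and C10, ring B = C5–C10, C11 = the CH2O carbon on C9.
- Configuration check: the target is (5S,9S,10R), with the C11 arm on C9 anti to the C10 methyl and syn to H5. (S)-Carvone supplies C5 unchanged, and the structures of the precursor and of the cyclised dione are consistent with the target, so no structure needed correcting.
- Assumption: the glycolate α-carbon in 16–19 forms without control and is written without configuration, since it ends as the CH2 group C11.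

**Step 1**
Reactants: 1 (S)-carvone
Product: 3 (5S)-2,6-dimethyl-5-(prop-1-en-2-yl)cyclohex-2-en-1-one (6-methylcarvone; C6 epimers), via lithium enolate 2 (not isolated)
Conditions: LiN(i-Pr)2 (commercial solution), THF, −78 °C; MeI, −78 to 0 °C
Reagents that add atoms: iodomethane, CI
Why: Kinetic α'-deprotonation gives the cross-conjugated enolate, which is C-methylated (enolate alkylation); the C6 epimer ratio does not matter because this centre is enolised again in step 2.

**Step 2**
Reactants: 3 6-methylcarvone; 4 acrylonitrile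
Product: 6 3-[(1R,6R)-1,3-dimethyl-2-oxo-6-(prop-1-en-2-yl)cyclohex-3-en-1-yl]propanenitrile (6-(2-cyanoethyl)-6-methylcarvone; cyanoethyl trans to isopropenyl), via lithium enolate 5 (not isolated)
Conditions: LiN(i-Pr)2, THF, −78 °C; acrylonitrile (slow addition), −78 °C; AcOH quench at −78 °C
Reagents that add atoms: none
Why: Michael addition (cyanoethylation) of the tetrasubstituted lithium enolate creates quaternary C10, the acceptor approaching the face anti to the neighbouring isopropenyl group so that the two arms end up trans; the cold quench should limit acrylonitrile oligomerisation and a second, intramolecular Michael addition of the nitrile anion to the enone.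

**Step 3**
Reactants: 6 6-(2-cyanoethyl)-6-methylcarvone
Product: 8 (5R,10R)-11-nordrim-7-ene-3,9-dione (trans-fused; H5 anti to the C10 methyl), via ketimine 7 (not isolated)
Conditions: Fe(acac)3 (30 mol%), PhSiH3 (2.5 equiv), degassed EtOH (0.02 M), 60 °C; then 1 M aq. HCl, THF, rt
Reagents that add atoms: water, O
Why: Proposed new method: an iron hydride formed from Fe(acac)3 and PhSiH3 in ethanol transfers a hydrogen atom to the CH2 terminus of the isopropenyl group, the tertiary C4 radical adds to the nitrile carbon C3, divalent iron reduces the iminyl radical to ketimine 7 (returning trivalent iron), and aqueous acid hydrolyses 7 to the C3 ketone. The closest known reaction types are iron-hydride hydrogen-atom-transfer cyclisations of alkenes onto ketones and enones, and Bu3SnH- or Cp2TiCl-mediated radical cyclisations onto nitriles. Ring A closes in the 6-exo-dig mode through a chair-like arrangement in which the C5 and C10 arms are both equatorial on ring B. No stereocentre is created (C4 carries two methyl groups, C3 is trigonal), and the trans ring fusion follows from the anti C5/C10 relationship fixed in step 2. The step needs hydrogen-atom transfer at the electron-rich 1,1-disubstituted alkene and not at the electron-poor trisubstituted C7=C8 enone alkene, which the substitution pattern secures; it also needs nitrile capture to outrun reduction or isomerisation of the radical, which high dilution, the quaternary C10 in the tether and the lack of any strain-free alternative ring closure should favour.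

**Step 4**
Reactants: 8 11-nordrim-7-ene-3,9-dione
Product: 9 3,3-(ethylenedioxy)-11-nordrim-7-en-9-one
Conditions: HOCH2CH2OH, p-TsOH·H2O (cat.), benzene, reflux, Dean–Stark
Reagents that add atoms: ethylene glycol, OCCO
Why: Acid-catalysed ketalisation should select the saturated C3 ketone over the C9 carbonyl, which is deactivated by conjugation and flanked by quaternary C10 and the methyl-bearing C8; no centre is epimerisable.

**Step 5**
Reactants: 9 3,3-(ethylenedioxy)-11-nordrim-7-en-9-one
Product: 10 7,8-epoxy-3,3-(ethylenedioxy)-11-nordriman-9-one (epoxide oxygen syn to H5, anti to the C10 methyl)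
Conditions: 30% aq. H2O2, NaOH (0.3 equiv), MeOH, 0 °C to rt
Reagents that add atoms: hydrogen peroxide, OO
Why: Weitz–Scheffer nucleophilic epoxidation, in which hydroperoxide adds to C7 along the axial trajectory on the H5 face (as carvone is epoxidised anti to its C5 substituent) and closes to the epoxide on that face, setting C7 and C8.

**Step 6**
Reactants: 10 7,8-epoxy ketone
Product: 12 (7S)-3,3-(ethylenedioxy)-11-nordrim-8-en-7-ol (hydroxyl pseudoaxial, syn to H5, anti to the C10 methyl), via epoxy hydrazone 11 (not isolated)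
Conditions: N2H4·H2O, AcOH (cat.), MeOH, 0 °C to rt
Reagents that add atoms: none
Why: Wharton transposition, in which the epoxy hydrazone opens to an allylic diazene that loses N2 to leave the C8=C9 alkene; the C7–O bond is never broken, so C7 keeps the configuration set in step 5.

**Step 7**
Reactants: 12 allylic alcohol
Product: 13 7-O-bromoacetyl ester of 12
Conditions: BrCH2COBr, pyridine, CH2Cl2, 0 °C
Reagents that add atoms: bromoacetyl bromide, O=C(Br)CBr
Why: Acylation of a secondary allylic alcohol by an acyl bromide with pyridine as acid acceptor, which leaves the ketal and C7 untouched.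

**Step 8**
Reactants: 13 bromoacetate; 14 isofraxidin (7-hydroxy-6,8-dimethoxycoumarin)
Product: 15 7-O-[(6,8-dimethoxy-2-oxo-2H-chromen-7-yl)oxy]acetyl ester of 12
Conditions: K2CO3, acetone, 50 °C
Reagents that add atoms: none
Why: Williamson ether synthesis, the phenoxide displacing the activated α-bromo ester bromide by SN2, so the aryl–O–CH2 bond is made at an unhindered carbon.

**Step 9**
Reactants: 15 aryloxyacetate
Product: 18 2-[(6,8-dimethoxy-2-oxo-2H-chromen-7-yl)oxy]-2-[3,3-(ethylenedioxy)-11-nordrim-7-en-9-yl]acetic acid (C9 arm anti to the C10 methyl; α-carbon epimers), via silyl ketene acetal 16 (not isolated), via trimethylsilyl ester 17 (not isolated)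
Conditions: LiN(SiMe3)2, Me3SiCl, THF, −78 °C, then rt to 60 °C; aq. citric acid
Reagents that add atoms: none
Why: Ireland–Claisen rearrangement, a suprafacial [3,3] shift from the pseudoaxial C7–O bond on the H5 face, so the new C9–C bond forms on that same face, anti to the C10 methyl (1,3-chirality transfer sets C9), and the alkene moves to C7=C8.

**Step 10**
Reactants: 18 α-aryloxy acid
Product: 20 7-{[(5S,9S,10R)-3,3-(ethylenedioxy)drim-7-en-11-yl]oxy}-6,8-dimethoxy-2H-chromen-2-one, via Barton ester 19 (not isolated)
Conditions: N-hydroxypyridine-2-thione, DCC, CH2Cl2, 0 °C to rt, dark; then t-BuSH, hν (tungsten lamp), rt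
Reagents that add atoms: none
Why: Barton reductive decarboxylation, in which the thiohydroxamate ester fragments to CO2 and a stabilised α-aryloxyalkyl radical that takes a hydrogen atom from the thiol; C9 is not involved.

**Step 11**
Reactants: 20 ketal
Product: 21 7-{[(5S,9S,10R)-3-oxodrim-7-en-11-yl]oxy}-6,8-dimethoxy-2H-chromen-2-one
Conditions: 1 M aq. HCl, THF, rt
Reagents that add atoms: water, O
Why: Acid hydrolysis of a dioxolane next to a gem-dimethyl carbon should be fast, and the aryl ether, coumarin and trisubstituted alkene should tolerate dilute acid at room temperature.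

**Step 12**
Reactants: 21 3-ketone
Product: 22 7-{[(1S,4aS,8aR)-2,5,5,8a-tetramethyl-6-oxo-1,4,4a,5,6,8a-hexahydronaphthalen-1-yl]methoxy}-6,8-dimethoxy-2H-chromen-2-one (target)
Conditions: IBX (2-iodoxybenzoic acid), DMSO, 75 °C
Reagents that add atoms: none
Why: IBX dehydrogenation of a ketone to its enone; C2 is the only enolisable position (C4 is quaternary), so only the C1=C2 alkene can form.

**Compound list**

1 | (S)-carvone | C=C(C)[C@H]1CC=C(C)C(=O)C1 | starting material
2 | lithium cross-conjugated enolate of 1 (not isolated) | C=C(C)[C@H]1CC=C(C)C(O[Li])=C1 | intermediate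
3 | (5S)-2,6-dimethyl-5-(prop-1-en-2-yl)cyclohex-2-en-1-one (6-methylcarvone, C6 epimers) | C=C(C)[C@H]1CC=C(C)C(=O)C1C | intermediate
4 | acrylonitrile | C=CC#N | starting material
5 | lithium enolate of 3 (not isolated) | C=C(C)[C@H]1CC=C(C)C(O[Li])=C1C | intermediate
6 | 3-[(1R,6R)-1,3-dimethyl-2-oxo-6-(prop-1-en-2-yl)cyclohex-3-en-1-yl]propanenitrile | C=C(C)[C@H]1CC=C(C)C(=O)[C@]1(C)CCC#N | intermediate
7 | 3-imino-11-nordrim-7-en-9-one, N–H ketimine (not isolated) | O=C1C(C)=CC[C@@H]2C(C)(C)C(=N)CC[C@]21C | intermediate
8 | (5R,10R)-11-nordrim-7-ene-3,9-dione, trans-fused | O=C1C(C)=CC[C@@H]2C(C)(C)C(=O)CC[C@]21C | intermediate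
9 | 3,3-(ethylenedioxy)-11-nordrim-7-en-9-one | O=C1C(C)=CC[C@@H]2C(C)(C)C3(OCCO3)CC[C@]21C | intermediate
10 | 7,8-epoxy-3,3-(ethylenedioxy)-11-nordriman-9-one, epoxide syn to H5 | O=C1[C@@]2(C)O[C@H]2C[C@@H]3C(C)(C)C4(OCCO4)CC[C@]31C | intermediate
11 | C9 hydrazone of 10 (not isolated) | NN=C1[C@@]2(C)O[C@H]2C[C@@H]3C(C)(C)C4(OCCO4)CC[C@]31C | intermediate
12 | (7S)-3,3-(ethylenedioxy)-11-nordrim-8-en-7-ol, OH syn to H5 | C1=C(C)[C@@H](O)C[C@@H]2C(C)(C)C3(OCCO3)CC[C@]21C | intermediate
13 | 7-O-bromoacetyl ester of 12 | C1=C(C)[C@@H](OC(=O)CBr)C[C@@H]2C(C)(C)C3(OCCO3)CC[C@]21C | intermediate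
14 | isofraxidin (7-hydroxy-6,8-dimethoxycoumarin) | COc1cc2ccc(=O)oc2c(OC)c1O | starting material
15 | 7-O-(isofraxidin-7-yloxy)acetyl ester of 12 | C1=C(C)[C@@H](OC(=O)COc3c(OC)cc4ccc(=O)oc4c3OC)C[C@@H]2C(C)(C)C5(OCCO5)CC[C@]21C | intermediate
16 | trimethylsilyl ketene acetal of 15 (not isolated) | C1=C(C)[C@@H](OC(O[Si](C)(C)C)=COc3c(OC)cc4ccc(=O)oc4c3OC)C[C@@H]2C(C)(C)C5(OCCO5)CC[C@]21C | intermediate
17 | trimethylsilyl ester of 18 (not isolated) | C[Si](C)(C)OC(=O)C(Oc1c(OC)cc2ccc(=O)oc2c1OC)[C@H]1C(C)=CC[C@@H]2C(C)(C)C3(OCCO3)CC[C@]21C | intermediate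
18 | 2-(isofraxidin-7-yloxy)-2-[3,3-(ethylenedioxy)-11-nordrim-7-en-9-yl]acetic acid, C9 arm anti to C10 methyl | OC(=O)C(Oc1c(OC)cc2ccc(=O)oc2c1OC)[C@H]1C(C)=CC[C@@H]2C(C)(C)C3(OCCO3)CC[C@]21C | intermediate
19 | N-acyloxypyridine-2-thione (Barton) ester of 18 (not isolated) | S=c1ccccn1OC(=O)C(Oc1c(OC)cc2ccc(=O)oc2c1OC)[C@H]1C(C)=CC[C@@H]2C(C)(C)C3(OCCO3)CC[C@]21C | intermediate
20 | 7-{[(5S,9S,10R)-3,3-(ethylenedioxy)drim-7-en-11-yl]oxy}-6,8-dimethoxy-2H-chromen-2-one | COc1cc2ccc(=O)oc2c(OC)c1OC[C@H]1C(C)=CC[C@@H]2C(C)(C)C3(OCCO3)CC[C@]21C | intermediate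
21 | 7-{[(5S,9S,10R)-3-oxodrim-7-en-11-yl]oxy}-6,8-dimethoxy-2H-chromen-2-one | COc1cc2ccc(=O)oc2c(OC)c1OC[C@H]1C(C)=CC[C@@H]2C(C)(C)C(=O)CC[C@]21C | intermediate
22 | 7-{[(1S,4aS,8aR)-2,5,5,8a-tetramethyl-6-oxo-1,4,4a,5,6,8a-hexahydronaphthalen-1-yl]methoxy}-6,8-dimethoxy-2H-chromen-2-one | COc1cc2ccc(=O)oc2c(OC)c1OC[C@H]1C(C)=CC[C@@H]2C(C)(C)C(=O)C=C[C@]21C | target

**Totals.** Total step count: 12. Longest linear sequence: 12 steps, from 1 to 22; 4 and 14 enter as purchased materials.

**Steps most likely to fail**

Step 3 (Proposed new method). The tertiary C4 radical may be reduced to the isopropyl group or returned to alkene isomers faster than the nitrile captures it, or the iminyl radical may reopen by β-scission before it is reduced. The fallback sets out from 6 and returns at 8, using the known epoxide-opening radical cyclisation onto nitriles with trivalent titanium. mCPBA should epoxidise only the isopropenyl group to give the side-chain epoxide F1. Cp2TiCl (from Cp2TiCl2 and Zn, THF) opens it to the same tertiary C4 radical, which closes ring A onto the nitrile while a second equivalent of the titanium reagent traps the iminyl radical. Acidic work-up then gives the 4-hydroxymethyl ketone F2 (C4 epimers). 1,1'-Thiocarbonyldiimidazole converts the primary alcohol into the imidazolide F3, and Barton–McCombie deoxygenation with Bu3SnH/AIBN at high tin hydride concentration restores the gem-dimethyl group of 8.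

Step 2. Anionic oligomerisation of acrylonitrile, or a second intramolecular Michael addition of the nitrile-stabilised anion to C7 of the enone, may consume the adduct. The fallback sets out from 3 and returns at 6. Enolate 5 is alkylated with allyl bromide, anti to the isopropenyl group, to give 6-allyl-6-methylcarvone F4. Disiamylborane hydroborates only the monosubstituted alkene to the alkylborane F5 (not isolated), and NaBO3·4H2O oxidises it to the primary alcohol F6. One-pot oxidation with TEMPO (cat.), PhI(OAc)2 and NH4OAc in MeCN–H2O converts the CH2OH group into the nitrile of 6.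

Step 6. Hydrazone formation at C9 may be too slow, since the carbonyl sits between quaternary C10 and the fully substituted epoxide carbon C8, and hydrazine may instead open the epoxide. The fallback sets out from 10 and returns at 12. NaBH4/CeCl3·7H2O reduces the C9 ketone to the epoxy alcohol F7 (C9 epimers), and NaH, CS2 then MeI give the xanthate F8. Bu3SnH/AIBN generates the C9 radical, which opens the epoxide to the C7 alkoxy radical; hydrogen transfer then gives 12 with C7 unchanged.

**Further compounds**

F1 | step 3 | 3-[(1R,6S)-1,3-dimethyl-6-(2-methyloxiran-2-yl)-2-oxocyclohex-3-en-1-yl]propanenitrile (epoxide epimers) | CC1(CO1)[C@H]1CC=C(C)C(=O)[C@]1(C)CCC#N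
F2 | step 3 | 4-(hydroxymethyl)-4,8,10-trimethyl analogue of 8 (12-hydroxy-11-nordrim-7-ene-3,9-dione, C4 epimers) | O=C1C(C)=CC[C@@H]2C(C)(CO)C(=O)CC[C@]21C
F3 | step 3 | O-imidazol-1-ylthiocarbonyl derivative of F2 | O=C1C(C)=CC[C@@H]2C(C)(COC(=S)n3ccnc3)C(=O)CC[C@]21C
F4 | step 2 | 6-allyl-6-methylcarvone, allyl trans to isopropenyl | C=C(C)[C@H]1CC=C(C)C(=O)[C@]1(C)CC=C
F5 | step 2 | disiamyl(alkyl)borane from F4 (not isolated) | C=C(C)[C@H]1CC=C(C)C(=O)[C@]1(C)CCCB(C(C)C(C)C)C(C)C(C)C
F6 | step 2 | 6-(3-hydroxypropyl)-6-methylcarvone | C=C(C)[C@H]1CC=C(C)C(=O)[C@]1(C)CCCO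
F7 | step 6 | 7,8-epoxy-3,3-(ethylenedioxy)-11-nordriman-9-ol (C9 epimers) | OC1[C@@]2(C)O[C@H]2C[C@@H]3C(C)(C)C4(OCCO4)CC[C@]31C
F8 | step 6 | S-methyl xanthate of F7 | CSC(=S)OC1[C@@]2(C)O[C@H]2C[C@@H]3C(C)(C)C4(OCCO4)CC[C@]31C
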